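## Retrosynthetic overview

- The SMILES reads as the meso (6R,6'S) isomer of ε,ε-carotene-3,3'-dione. Both C7=C8 bonds are cut (two successive Julia–Kocienski olefinations) to a C20 polyene dialdehyde and two ring sulfones of opposite C6 configuration; the ring ketones travel as 3R silyl ethers and are restored last with MnO2.
- Both C6 configurations come from one racemic ring synthesis: a catalyst-controlled carbonyl reduction turns the racemic enone into two 3R diastereomers, which are separated later and used one after the other.
- The enone ring goes back, by methyl addition with carbonyl transposition, to a 3-ethoxy enone. Its C2–C3 and C4–C5 bonds form together when ethoxyethyne is inserted by nickel catalysis into the C5–C2 bond of a cyclobutanone; that bond is absent from the target and is made on purpose by a keteniminium–isobutene [2+2].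
- Enabling feature: in each end ring the run C5–C6–C1–C2 holds the quaternary gem-dimethyl carbon C1 between the stereocentre C6 and the methylene C2. It can therefore be closed as a strained cyclobutanone (C5 carbonyl) whose unsubstituted C2 side opens selectively and whose alkyl–nickel species has no β-hydrogen, while C3–C4 is an oxygenated two-carbon unit (an ynol ether).
- Ring order: the four-membered ring C5–C6–C1–C2 first, then its expansion to the six-membered end ring; the C40 chain is assembled afterwards.

Key step: step 3

Remarks before the steps: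
- Locants C1–C7 follow carotenoid numbering: C1 gem-dimethyl carbon, C2 methylene, C3 carbonyl carbon, C4 =CH, C5 methyl-bearing sp2 carbon, C6 stereocentre, C7 first chain carbon.
- Assumption: in the oxazaborolidine reduction the alkenyl flank of the ketone acts as the large group, so the (S)-catalyst gives the 3R carbinol. The opposite C3 configuration would serve equally, because C3 ends as a ketone.
- Assumption: the C20 dialdehyde (crocetindialdehyde) is bought from a specialty carotenoid supplier.

## Route

Step 1
Reactants: 1 N,N-dimethylacrylamide; 2 4-methoxybenzyl alcohol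
Product: 3 3-[(4-methoxybenzyl)oxy]-N,N-dimethylpropanamide
Conditions: KOtBu (10 mol%), THF, 0 °C to rt, slight excess of 2
Reagents that add atoms: none
Why: Alkoxide-catalysed oxa-Michael addition of a primary alcohol to an acrylamide should give the β-alkoxy amide directly, and no stereocentre is formed.

Step 2
Reactants: 3 the amide; 4 2-methylpropene
Product: 7 (±)-2-{[(4-methoxybenzyl)oxy]methyl}-3,3-dimethylcyclobutan-1-one, via keteniminium triflate 5 (not isolated), via cyclobutaniminium triflate 6 (not isolated)
Conditions: (CF3SO2)2O, 2,4,6-collidine, excess condensed 4, CH2Cl2, −40 °C to rt, sealed vessel; then aq. NaHCO3, rt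
Reagents that add atoms: water, O
Why: In this keteniminium–olefin [2+2] cycloaddition the electrophilic central carbon of 5 should bond to the CH2 terminus of isobutene and the tertiary cation should close onto the enamine carbon, which puts the gem-dimethyl carbon next to the new stereocentre (formed as the racemate, as the meso target requires), and hydrolysis of 6 should give the cyclobutanone.

Step 3
Reactants: 7 the cyclobutanone; 8 ethoxyethyne
Product: 9 (±)-3-ethoxy-6-{[(4-methoxybenzyl)oxy]methyl}-5,5-dimethylcyclohex-2-en-1-one
Conditions: Ni(cod)2 (10 mol%), PCy3 (20 mol%), toluene, 80 °C, slow addition of 8 (3 equiv)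
Reagents that add atoms: none
Why: Proposed new method: zerovalent nickel should join the C5 carbonyl of 7 and the ynol ether 8 by oxidative cyclisation to a spiro oxanickelacyclopentene in which the nucleophilic CH terminus of 8 (C4) is bonded to C5 and the ethoxy-bearing carbon (C3) to nickel, β-carbon elimination should then move the ring methylene C2 from C5 to nickel with release of the cyclobutane strain, and C(sp3)–C(sp2) reductive elimination should form C2–C3. The closest known reaction type is the nickel-catalysed insertion of internal dialkyl and aryl alkynes into cyclobutanones and into 2-substituted azetidin-3-ones, which gives six-membered enones by the same three events; the terminal ynol ether as two-carbon partner is the untested element, and its orientation is argued from nickel-catalysed couplings of ynamides with aldehydes, where the heteroatom-bearing carbon ends on nickel. The six-membered ring is closed as a formal [4+2] ring expansion, its last bond by reductive elimination from a seven-membered nickelacycle. No stereocentre is created and the one at C6 is not touched, so 9 stays racemic. The step needs site selectivity for the C5–C2 over the C5–C6 bond, which the unsubstituted methylene opposite the substituted C6 should secure, and one alkyne orientation, which the push–pull polarisation of 8 and the conjugated vinylogous ester product favour. The alkyl–nickel intermediate cannot undergo β-hydride elimination because C1 is quaternary.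

Step 4
Reactants: 9 the vinylogous ester
Product: 11 (±)-4-{[(4-methoxybenzyl)oxy]methyl}-3,5,5-trimethylcyclohex-2-en-1-one, via tertiary allylic alcohol 10 (not isolated)
Conditions: MeLi, anhydrous CeCl3, THF, −78 °C; then 1 M HCl, THF, 0 °C
Reagents that add atoms: methyllithium, [Li]C; water, O
Why: In this Stork–Danheiser sequence the organocerium reagent should add 1,2 to the vinylogous ester carbonyl without enolising the β-alkoxy ketone, and acid should hydrolyse the enol ether and dehydrate 10 to the transposed enone, in which the former carbonyl carbon C5 carries the methyl group and C6 is untouched.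

Step 5
Reactants: 11 the racemic enone
Product: 12 (1R)-4-{[(4-methoxybenzyl)oxy]methyl}-3,5,5-trimethylcyclohex-2-en-1-ol as the pair of C4 epimers (carotenoid locants: 3R with 6R or 6S)
Conditions: (S)-2-methyl-CBS-oxazaborolidine (20 mol%), catecholborane, toluene, −78 °C; then MeOH, aq. NaOH
Reagents that add atoms: none
Why: Corey–Bakshi–Shibata reduction under catalyst control should deliver hydride to the same carbonyl face of both enantiomers of 11, which turns the racemate into two diastereomers that share the 3R carbinol centre and differ at C6, so that an ordinary separation later resolves C6.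

Step 6
Reactants: 12 the epimer pair of alcohols
Product: 13 tert-butyl{[(1R)-4-{[(4-methoxybenzyl)oxy]methyl}-3,5,5-trimethylcyclohex-2-en-1-yl]oxy}dimethylsilane as the pair of C4 epimers
Conditions: TBSCl, imidazole, DMF, rt
Reagents that add atoms: tert-butyldimethylsilyl chloride, CC(C)(C)[Si](C)(C)Cl
Why: Standard silylation of a secondary allylic alcohol should protect the C3 oxygen through the oxidative and basic steps that follow.

Step 7
Reactants: 13 the epimer pair of silyl ethers
Product: 14 [(4R)-4-{[tert-butyl(dimethyl)silyl]oxy}-2,6,6-trimethylcyclohex-2-en-1-yl]methanol as the pair of C1 epimers (carotenoid locants: 3R with 6R or 6S)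
Conditions: DDQ, CH2Cl2/pH 7 phosphate buffer, 0 °C
Reagents that add atoms: none
Why: Oxidative cleavage of a 4-methoxybenzyl ether by DDQ is much faster than oxidation of an allylic silyl ether and should free only the primary alcohol at C7.

Step 8
Reactants: 14 the epimer pair of primary alcohols
Product: 15 5-({[(4R)-4-{[tert-butyl(dimethyl)silyl]oxy}-2,6,6-trimethylcyclohex-2-en-1-yl]methyl}sulfanyl)-1-phenyl-1H-tetrazole as the pair of C1 epimers
Conditions: 1-phenyl-1H-tetrazole-5-thiol, PPh3, DIAD, THF, 0 °C to rt
Reagents that add atoms: 1-phenyl-1H-tetrazole-5-thiol, SC1=NN=NN1c1ccccc1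
Why: Mitsunobu thioetherification of a primary alcohol should install the tetrazolyl sulfide at C7 without touching C6, which bears only a hydrogen and no leaving group.

Step 9
Reactants: 15 the epimer pair of sulfides
Product: 16 5-({[(1R,4R)-4-{[tert-butyl(dimethyl)silyl]oxy}-2,6,6-trimethylcyclohex-2-en-1-yl]methyl}sulfonyl)-1-phenyl-1H-tetrazole (3R,6R) and 17 its (1S,4R) epimer (3R,6S), separated after the oxidation
Conditions: (NH4)6Mo7O24·4H2O (20 mol%), 30% aq. H2O2, EtOH, 0 °C to rt; then preparative HPLC on silica
Reagents that add atoms: hydrogen peroxide, OO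
Why: Molybdate-catalysed peroxide oxidation should take the sulfide to the sulfone without epoxidising the trisubstituted alkene, and the two sulfones are diastereomers that should separate on silica, which completes the resolution of C6.

Step 10
Reactants: 16 the (3R,6R)-sulfone; 18 crocetindialdehyde, (2E,4E,6E,8E,10E,12E,14E)-2,6,11,15-tetramethylhexadeca-2,4,6,8,10,12,14-heptaenedial (4 equiv)
Product: 19 (3R,6R)-3-{[tert-butyl(dimethyl)silyl]oxy}-8'-apo-ε-caroten-8'-al (all-E)
Conditions: KN(SiMe3)2 added to 16 and 18 in THF, −78 °C to rt; aq. NH4Cl; excess 18 recovered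
Reagents that add atoms: none
Why: Julia–Kocienski olefination (addition, Smiles rearrangement, loss of SO2 and the tetrazololate) should form the C7=C8 bond with E preference, the excess of dialdehyde should hold the reaction at mono-olefination, and C6 is not acidified because the carbanion sits at C7.

Step 11
Reactants: 17 the (3R,6S)-sulfone; 19 the C30 aldehyde
Product: 20 (3R,6R,3'R,6'S)-3,3'-bis{[tert-butyl(dimethyl)silyl]oxy}-ε,ε-carotene (all-E)
Conditions: KN(SiMe3)2 added to 17 (1.2 equiv) and 19 in THF, −78 °C to rt; aq. NH4Cl; then heptane, 80 °C, dark, argon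
Reagents that add atoms: none
Why: A second Julia–Kocienski olefination should attach the ring of opposite C6 configuration to the other end, which fixes the meso relationship of C6 and C6', and mild heating should convert any hindered 7Z or 7'Z bond to E.

Step 12
Reactants: 20 the bis-silyl ether
Product: 21 (3R,6R,3'R,6'S)-ε,ε-carotene-3,3'-diol
Conditions: Bu4NF, THF, 0 °C to rt, dark, argon
Reagents that add atoms: none
Why: Fluoride-mediated desilylation should free both allylic alcohols without affecting the polyene or the C6 centres.

Step 13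
Reactants: 21 the diol
Product: 22 (6R,6'S)-ε,ε-carotene-3,3'-dione (meso), the target
Conditions: activated MnO2 (excess), CH2Cl2, rt, dark
Reagents that add atoms: none
Why: Manganese dioxide oxidises allylic alcohols selectively under neutral heterogeneous conditions, so both C3 carbinols should become enone carbonyls while the γ-stereocentres C6 and C6' and the polyene are left alone.

## Compound list

1 | N,N-dimethylacrylamide | C=CC(=O)N(C)C | starting material
2 | 4-methoxybenzyl alcohol | COc1ccc(CO)cc1 | starting material
3 | 3-[(4-methoxybenzyl)oxy]-N,N-dimethylpropanamide | COc1ccc(COCCC(=O)N(C)C)cc1 | intermediate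
4 | 2-methylpropene | CC(C)=C | starting material
5 | N-{3-[(4-methoxybenzyl)oxy]prop-1-en-1-ylidene}-N-methylmethanaminium trifluoromethanesulfonate (keteniminium triflate) | COc1ccc(COCC=C=[N+](C)C)cc1.[O-]S(=O)(=O)C(F)(F)F | intermediate
6 | (±)-N-(2-{[(4-methoxybenzyl)oxy]methyl}-3,3-dimethylcyclobutylidene)-N-methylmethanaminium trifluoromethanesulfonate (cyclobutaniminium triflate) | COc1ccc(COCC2C(=[N+](C)C)CC2(C)C)cc1.[O-]S(=O)(=O)C(F)(F)F | intermediate
7 | (±)-2-{[(4-methoxybenzyl)oxy]methyl}-3,3-dimethylcyclobutan-1-one | COc1ccc(COCC2C(=O)CC2(C)C)cc1 | intermediate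
8 | ethoxyethyne | CCOC#C | starting material
9 | (±)-3-ethoxy-6-{[(4-methoxybenzyl)oxy]methyl}-5,5-dimethylcyclohex-2-en-1-one | CCOC1=CC(=O)C(COCc2ccc(OC)cc2)C(C)(C)C1 | intermediate
10 | (±)-3-ethoxy-6-{[(4-methoxybenzyl)oxy]methyl}-1,5,5-trimethylcyclohex-2-en-1-ol (diastereomer mixture) | CCOC1=CC(C)(O)C(COCc2ccc(OC)cc2)C(C)(C)C1 | intermediate
11 | (±)-4-{[(4-methoxybenzyl)oxy]methyl}-3,5,5-trimethylcyclohex-2-en-1-one | CC1=CC(=O)CC(C)(C)C1COCc1ccc(OC)cc1 | intermediate
12 | (1R)-4-{[(4-methoxybenzyl)oxy]methyl}-3,5,5-trimethylcyclohex-2-en-1-ol, pair of C4 epimers (3R; 6R and 6S) | CC1=C[C@H](O)CC(C)(C)C1COCc1ccc(OC)cc1 | intermediate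
13 | tert-butyl{[(1R)-4-{[(4-methoxybenzyl)oxy]methyl}-3,5,5-trimethylcyclohex-2-en-1-yl]oxy}dimethylsilane, pair of C4 epimers | CC1=C[C@H](O[Si](C)(C)C(C)(C)C)CC(C)(C)C1COCc1ccc(OC)cc1 | intermediate
14 | [(4R)-4-{[tert-butyl(dimethyl)silyl]oxy}-2,6,6-trimethylcyclohex-2-en-1-yl]methanol, pair of C1 epimers | CC1=C[C@H](O[Si](C)(C)C(C)(C)C)CC(C)(C)C1CO | intermediate
15 | 5-({[(4R)-4-{[tert-butyl(dimethyl)silyl]oxy}-2,6,6-trimethylcyclohex-2-en-1-yl]methyl}sulfanyl)-1-phenyl-1H-tetrazole, pair of C1 epimers | CC1=C[C@H](O[Si](C)(C)C(C)(C)C)CC(C)(C)C1CSC1=NN=NN1c1ccccc1 | intermediate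
16 | 5-({[(1R,4R)-4-{[tert-butyl(dimethyl)silyl]oxy}-2,6,6-trimethylcyclohex-2-en-1-yl]methyl}sulfonyl)-1-phenyl-1H-tetrazole (3R,6R) | CC1=C[C@H](O[Si](C)(C)C(C)(C)C)CC(C)(C)[C@H]1CS(=O)(=O)C1=NN=NN1c1ccccc1 | intermediate
17 | 5-({[(1S,4R)-4-{[tert-butyl(dimethyl)silyl]oxy}-2,6,6-trimethylcyclohex-2-en-1-yl]methyl}sulfonyl)-1-phenyl-1H-tetrazole (3R,6S) | CC1=C[C@H](O[Si](C)(C)C(C)(C)C)CC(C)(C)[C@@H]1CS(=O)(=O)C1=NN=NN1c1ccccc1 | intermediate
18 | crocetindialdehyde, (2E,4E,6E,8E,10E,12E,14E)-2,6,11,15-tetramethylhexadeca-2,4,6,8,10,12,14-heptaenedial | O=C/C(C)=C/C=C/C(C)=C/C=C/C=C(C)/C=C/C=C(C)/C=O | starting material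
19 | (3R,6R)-3-{[tert-butyl(dimethyl)silyl]oxy}-8'-apo-ε-caroten-8'-al | CC1=C[C@H](O[Si](C)(C)C(C)(C)C)CC(C)(C)[C@H]1/C=C/C(C)=C/C=C/C(C)=C/C=C/C=C(C)/C=C/C=C(C)/C=O | intermediate
20 | (3R,6R,3'R,6'S)-3,3'-bis{[tert-butyl(dimethyl)silyl]oxy}-ε,ε-carotene | CC1=C[C@H](O[Si](C)(C)C(C)(C)C)CC(C)(C)[C@@H]1/C=C/C(C)=C/C=C/C(C)=C/C=C/C=C(C)/C=C/C=C(C)/C=C/[C@H]1C(C)=C[C@H](O[Si](C)(C)C(C)(C)C)CC1(C)C | intermediate
21 | (3R,6R,3'R,6'S)-ε,ε-carotene-3,3'-diol | CC1=C[C@H](O)CC(C)(C)[C@@H]1/C=C/C(C)=C/C=C/C(C)=C/C=C/C=C(C)/C=C/C=C(C)/C=C/[C@H]1C(C)=C[C@H](O)CC1(C)C | intermediate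
22 | (6R,6'S)-ε,ε-carotene-3,3'-dione (meso) | CC1=CC(=O)CC(C)(C)[C@@H]1/C=C/C(C)=C/C=C/C(C)=C/C=C/C=C(C)/C=C/C=C(C)/C=C/[C@H]1C(C)=CC(=O)CC1(C)C | target

## Step count and risks

Total step count: 13. Longest linear sequence: 13 steps (from 1 and 2 to 22; both sulfones come from the same line).

Steps most likely to fail:

1. Step 3 (proposed new method). The terminal ynol ether may oligomerise on nickel faster than it inserts, or the C5–C6 bond may open instead of the C5–C2 bond. Fallback with known chemistry, reaching the same racemic vinylogous ester by enolate alkylation instead of C–C activation: it sets out from 2. NaH and chloromethyl methyl sulfide (NaI, THF) should give 4-methoxybenzyl (methylsulfanyl)methyl ether F1. SO2Cl2 (CH2Cl2, −78 °C) should convert it into 4-methoxybenzyl chloromethyl ether F2. The lithium enolate of commercial 3-ethoxy-5,5-dimethylcyclohex-2-en-1-one (LiN(iPr)2, THF, −78 °C, kinetic deprotonation at the methylene between the carbonyl and the gem-dimethyl carbon) is then alkylated with F2, and the route is rejoined at 9.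

2. Step 5. Catalyst control over the carbonyl face may be weak, because the two flanks of the ketone differ little in size, and each separated diastereomer would then carry low C6 purity. Fallback with an enzymatic resolution: it sets out from 11. NaBH4 with CeCl3·7H2O (MeOH, −78 °C) should give all four stereoisomers of 4-{[(4-methoxybenzyl)oxy]methyl}-3,5,5-trimethylcyclohex-2-en-1-ol F3. A lipase (Pseudomonas fluorescens lipase, vinyl acetate, tert-butyl methyl ether, rt) should acetylate only the 1R alcohols to (1R)-4-{[(4-methoxybenzyl)oxy]methyl}-3,5,5-trimethylcyclohex-2-en-1-yl acetate F4 (both C4 epimers), which is separated on silica from the unreacted 1S alcohols. K2CO3 in MeOH then returns the route to 12.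

3. Step 10. The dialdehyde may be olefinated at both ends, and the sulfone may be consumed by self-condensation before it meets the poorly soluble polyenal. Fallback that differentiates the two ends of the linchpin by protection instead of by excess: it sets out from 18. Neopentyl glycol (1 equiv, pyridinium p-toluenesulfonate, CH2Cl2) should give, after chromatography, the mono-acetal (2E,4E,6E,8E,10E,12E,14E)-15-(5,5-dimethyl-1,3-dioxan-2-yl)-2,6,11-trimethylhexadeca-2,4,6,8,10,12,14-heptaenal F5. Julia–Kocienski olefination of 16 with one equivalent of F5 (KN(SiMe3)2, THF, −78 °C) should give the acetal-protected apo-carotenal, 2-[(3R,6R)-3-{[tert-butyl(dimethyl)silyl]oxy}-8'-apo-ε-caroten-8'-yl]-5,5-dimethyl-1,3-dioxane F6. Dilute acid (pyridinium p-toluenesulfonate, acetone/water, rt) unmasks the aldehyde, and the route is rejoined at 19.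

## Further compounds

F1 | step 3 | 4-methoxybenzyl (methylsulfanyl)methyl ether | COc1ccc(COCSC)cc1
F2 | step 3 | 4-methoxybenzyl chloromethyl ether | COc1ccc(COCCl)cc1
F3 | step 5 | 4-{[(4-methoxybenzyl)oxy]methyl}-3,5,5-trimethylcyclohex-2-en-1-ol, all four stereoisomers | CC1=CC(O)CC(C)(C)C1COCc1ccc(OC)cc1
F4 | step 5 | (1R)-4-{[(4-methoxybenzyl)oxy]methyl}-3,5,5-trimethylcyclohex-2-en-1-yl acetate, pair of C4 epimers | CC1=C[C@H](OC(C)=O)CC(C)(C)C1COCc1ccc(OC)cc1
F5 | step 10 | (2E,4E,6E,8E,10E,12E,14E)-15-(5,5-dimethyl-1,3-dioxan-2-yl)-2,6,11-trimethylhexadeca-2,4,6,8,10,12,14-heptaenal | O=C/C(C)=C/C=C/C(C)=C/C=C/C=C(C)/C=C/C=C(C)/C1OCC(C)(C)CO1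
F6 | step 10 | 2-[(3R,6R)-3-{[tert-butyl(dimethyl)silyl]oxy}-8'-apo-ε-caroten-8'-yl]-5,5-dimethyl-1,3-dioxane | CC1=C[C@H](O[Si](C)(C)C(C)(C)C)CC(C)(C)[C@H]1/C=C/C(C)=C/C=C/C(C)=C/C=C/C=C(C)/C=C/C=C(C)/C1OCC(C)(C)CO1
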